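**Strategy**

- Retrosynthesis: the two benzyl groups (ring A ester, ring B ether) come off last. Ring A is then cut at C5-C6 and C1-C2 into an aryl but-2-ynoate and a 2-alkoxycarbonyl-1,1,3-trioxygenated butadiene. The alkynoate is cut at the depside C-O bond into but-2-ynoic acid and ring B.
- Forward: ring B is bought as atraric acid and its chelated 2-OH is benzylated. The free 4-OH is esterified with but-2-ynoic acid, so the depside ester exists before ring A does. The diene is made from dibenzyl malonate and acetyl chloride. A Diels-Alder reaction with aromatization builds ring A on the ester, and hydrogenolysis ends the route.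
- Enabling feature: ring A is a hexasubstituted benzene. Its C1 (depside carbonyl) and C6 (CH3) are the two sp carbons of a but-2-ynoate. Its C2 (OH), C3 (CO2H), C4 (OMe) and C5 (H) are the four diene carbons of an O-methylated acetylmalonate. The di-ortho-substituted aryl ester therefore never has to be made by acylating with a hindered acid.
- Stereochemistry: the target is achiral. The single sp3 ketal carbon of the cycloadduct forms racemic and disappears on aromatization.

Key step: step 8

Remark on the chemistry: the geometry of the silyl ketene acetal double bond of the diene is left open, since that carbon ends as an aromatic carbon. Trimethylsilyl is chosen as the silyl group because it traps the malonate-type dienolate without additives and leaves the arene on dilute acid.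

Step 1
Reactants: 1 methyl 2,4-dihydroxy-3,6-dimethylbenzoate (atraric acid)
Product: 2 methyl 4-(allyloxy)-2-hydroxy-3,6-dimethylbenzoate
Conditions: allyl bromide, K2CO3, acetone, reflux
Reagents that add atoms: allyl bromide, C=CCBr
Why: Williamson etherification under weak-base conditions: the 2-OH is tied up in a hydrogen bond to the ester carbonyl and sits between the ester and a methyl group, so only the free and more acidic 4-OH should be allylated.

Step 2
Reactants: 2 methyl 4-(allyloxy)-2-hydroxy-3,6-dimethylbenzoate
Product: 3 methyl 4-(allyloxy)-2-(benzyloxy)-3,6-dimethylbenzoate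
Conditions: BnBr, K2CO3, DMF, 60 °C
Reagents that add atoms: benzyl bromide, BrCc1ccccc1
Why: Williamson benzylation of a chelated salicylate OH, which needs the dipolar solvent and heat but is routine; the allyl ether and the methyl ester do not react.

Step 3
Reactants: 3 methyl 4-(allyloxy)-2-(benzyloxy)-3,6-dimethylbenzoate
Product: 4 methyl 2-(benzyloxy)-4-hydroxy-3,6-dimethylbenzoate
Conditions: Pd(PPh3)4 (5 mol%), morpholine, THF, rt
Reagents that add atoms: none
Why: Tsuji-Trost deallylation: zerovalent palladium ionizes the aryl allyl ether to a pi-allyl complex that morpholine intercepts, and benzyl ethers and esters are inert to it.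

Step 4
Reactants: 4 methyl 2-(benzyloxy)-4-hydroxy-3,6-dimethylbenzoate; 5 but-2-ynoic acid
Product: 6 methyl 2-(benzyloxy)-4-(but-2-ynoyloxy)-3,6-dimethylbenzoate
Conditions: DCC, DMAP (5 mol%), CH2Cl2, 0 °C to rt
Reagents that add atoms: none
Why: Steglich esterification of an unhindered acid with the only free phenol; the low temperature and small DMAP charge limit base-induced isomerization of the ynoate to the allenoate.

Step 5
Reactants: 7 dibenzyl malonate; 8 acetyl chloride
Product: 9 dibenzyl 2-acetylmalonate
Conditions: MgCl2, Et3N, MeCN, 0 °C to rt; then 1 M HCl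
Reagents that add atoms: none
Why: Magnesium-mediated C-acylation of a malonate (MgCl2/Et3N soft enolization): the chelated magnesium enolate is acylated on carbon and the more acidic product stays chelated, which prevents a second acylation.

Step 6
Reactants: 9 dibenzyl 2-acetylmalonate
Product: 10 dibenzyl 2-(1-methoxyethylidene)malonate
Conditions: TMSCHN2 (2 M in hexanes), toluene/MeOH 4:1, 0 °C to rt
Reagents that add atoms: trimethylsilyldiazomethane, C[Si](C)(C)C=[N+]=[N-]
Why: O-methylation of an acidic, fully enolized beta-tricarbonyl compound with a diazoalkane: the enol protonates the reagent and the resulting methyldiazonium ion is taken up by the enolate oxygen, the central carbon being tertiary and shielded by two benzyl esters.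

Step 7
Reactants: 10 dibenzyl 2-(1-methoxyethylidene)malonate
Product: 12 benzyl 2-[(benzyloxy)(trimethylsilyloxy)methylidene]-3-methoxybut-3-enoate (crude), via lithium dienolate 11 (not isolated)
Conditions: LiN(iPr)2 (lithium diisopropylamide), THF, −78 °C; then TMSCl, −78 °C to rt; pentane, filtration under argon, volatiles removed in vacuo; used crude
Reagents that add atoms: chlorotrimethylsilane, C[Si](C)(C)Cl
Why: Vinylogous deprotonation of an alkylidene malonate at the gamma-methyl group and O-silylation of the extended enolate, the standard entry to Brassard-type vinylketene silyl acetals; the malonate carbon is fully substituted, so silicon goes to oxygen.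

Step 8
Reactants: 6 methyl 2-(benzyloxy)-4-(but-2-ynoyloxy)-3,6-dimethylbenzoate; 12 benzyl 2-[(benzyloxy)(trimethylsilyloxy)methylidene]-3-methoxybut-3-enoate
Product: 15 methyl 2-(benzyloxy)-4-{[3-(benzyloxycarbonyl)-2-hydroxy-4-methoxy-6-methylbenzoyl]oxy}-3,6-dimethylbenzoate, via cyclohexadiene cycloadduct 13 (not isolated), via aryl trimethylsilyl ether 14 (not isolated)
Conditions: 12 (2.5 equiv), toluene, 110 °C, sealed tube; then 1 M HCl, THF, rt
Reagents that add atoms: none
Why: Proposed new method: the closest known reaction type is the thermal Diels-Alder reaction of 1-alkoxy-1-silyloxy-3-oxygenated butadienes (Brassard-type vinylketene acetals) with alkynoates and aromatization to salicylates, which has not been shown for a diene that also bears a 2-alkoxycarbonyl group or for an aryl but-2-ynoate. The diene CH2 terminus, activated by the 3-methoxy group and vinylogously by the ketene acetal oxygens, attacks the methyl-bearing beta-carbon of the ynoate while the ketene acetal carbon bonds to the alpha-carbon, either in one asynchronous concerted (4+2) event or as a vinylogous Mukaiyama-Michael addition followed by collapse of the allenolate onto the silyloxycarbenium carbon, and both courses end at the same 1,4-cyclohexadiene 13. This intermolecular (4+2) cycloaddition closes the six-membered carbocycle of ring A by forming the C5-C6 and C1-C2 bonds; dilute acid then ionizes the mixed benzyl silyl ketal, benzyl alcohol leaves across C2/C5 to give aryl silyl ether 14, and hydrolysis of the O-Si bond frees a phenol that is held by hydrogen bonds to both neighbouring ester carbonyls. The only new stereocenter is the ketal carbon of 13, which forms racemic and is erased on aromatization, so no stereocontrol is required. The step does need regiocontrol, and polarity matching supplies it: all donors of the diene feed the same terminus and the ynoate offers one electrophilic beta-carbon, so CH3 ends at C6 and OH at C2 beside the depside carbonyl. Reactivity is helped by the aryl ester, which lowers the LUMO of the ynoate below that of an alkyl ester, by the three oxygen donors that compensate the ester on the diene, and by the benzyl cap on ring B, which removes the only acidic proton able to quench the ketene acetal.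

Step 9
Reactants: 15 methyl 2-(benzyloxy)-4-{[3-(benzyloxycarbonyl)-2-hydroxy-4-methoxy-6-methylbenzoyl]oxy}-3,6-dimethylbenzoate
Product: 16 methyl 4-[(3-carboxy-2-hydroxy-4-methoxy-6-methylbenzoyl)oxy]-2-hydroxy-3,6-dimethylbenzoate (target CNP0265145.0)
Conditions: H2 (1 atm), Pd/C (10% palladium on carbon), EtOAc, rt
Reagents that add atoms: none
Why: Catalytic hydrogenolysis cleaves the benzyl ester and the aryl benzyl ether in one operation, while the depside aryl ester, the methyl ester and the aryl methyl ether are untouched and ethyl acetate rules out transesterification.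

**Compound list**

1 | methyl 2,4-dihydroxy-3,6-dimethylbenzoate (atraric acid, ring B) | COC(=O)c1c(C)cc(O)c(C)c1O | starting material
2 | methyl 4-(allyloxy)-2-hydroxy-3,6-dimethylbenzoate | COC(=O)c1c(C)cc(OCC=C)c(C)c1O | intermediate
3 | methyl 4-(allyloxy)-2-(benzyloxy)-3,6-dimethylbenzoate | COC(=O)c1c(C)cc(OCC=C)c(C)c1OCc1ccccc1 | intermediate
4 | methyl 2-(benzyloxy)-4-hydroxy-3,6-dimethylbenzoate | COC(=O)c1c(C)cc(O)c(C)c1OCc1ccccc1 | intermediate
5 | but-2-ynoic acid | CC#CC(=O)O | starting material
6 | methyl 2-(benzyloxy)-4-(but-2-ynoyloxy)-3,6-dimethylbenzoate (aryl but-2-ynoate, dienophile) | COC(=O)c1c(C)cc(OC(=O)C#CC)c(C)c1OCc1ccccc1 | intermediate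
7 | dibenzyl malonate | O=C(CC(=O)OCc1ccccc1)OCc1ccccc1 | starting material
8 | acetyl chloride | CC(=O)Cl | starting material
9 | dibenzyl 2-acetylmalonate | CC(=O)C(C(=O)OCc1ccccc1)C(=O)OCc1ccccc1 | intermediate
10 | dibenzyl 2-(1-methoxyethylidene)malonate | COC(C)=C(C(=O)OCc1ccccc1)C(=O)OCc1ccccc1 | intermediate
11 | lithium dienolate of 10 (lithium 1-(benzyloxy)-2-(benzyloxycarbonyl)-3-methoxybuta-1,3-dien-1-olate), not isolated | [Li+].[O-]C(OCc1ccccc1)=C(C(=O)OCc1ccccc1)C(=C)OC | intermediate
12 | benzyl 2-[(benzyloxy)(trimethylsilyloxy)methylidene]-3-methoxybut-3-enoate (diene, ketene acetal geometry not defined) | C=C(OC)C(C(=O)OCc1ccccc1)=C(OCc1ccccc1)O[Si](C)(C)C | intermediate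
13 | cyclohexa-1,4-diene cycloadduct: ring A carbons with C2 as mixed benzyl trimethylsilyl ketal and C5 as CH2, racemic, not isolated | COC1=C(C(=O)OCc2ccccc2)C(OCc2ccccc2)(O[Si](C)(C)C)C(C(=O)Oc2cc(C)c(C(=O)OC)c(OCc3ccccc3)c2C)=C(C)C1 | intermediate
14 | methyl 2-(benzyloxy)-4-{[3-(benzyloxycarbonyl)-4-methoxy-6-methyl-2-(trimethylsilyloxy)benzoyl]oxy}-3,6-dimethylbenzoate, not isolated | COC(=O)c1c(C)cc(OC(=O)c2c(C)cc(OC)c(C(=O)OCc3ccccc3)c2O[Si](C)(C)C)c(C)c1OCc1ccccc1 | intermediate
15 | methyl 2-(benzyloxy)-4-{[3-(benzyloxycarbonyl)-2-hydroxy-4-methoxy-6-methylbenzoyl]oxy}-3,6-dimethylbenzoate | COC(=O)c1c(C)cc(OC(=O)c2c(C)cc(OC)c(C(=O)OCc3ccccc3)c2O)c(C)c1OCc1ccccc1 | intermediate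
16 | methyl 4-[(3-carboxy-2-hydroxy-4-methoxy-6-methylbenzoyl)oxy]-2-hydroxy-3,6-dimethylbenzoate (CNP0265145.0, achiral) | COC(=O)c1c(C)cc(OC(=O)c2c(C)cc(OC)c(C(=O)O)c2O)c(C)c1O | target

**Step count**

Total steps: 9. Longest linear sequence: 6 steps (steps 1, 2, 3, 4, 8, 9). The diene arm (steps 5, 6, 7) joins at step 8.

**Steps most likely to fail**

1. Step 8 (Proposed new method).
   - Risk: the ester-bearing push-pull diene may add too slowly to the beta-methyl ynoate at temperatures it survives. It may also be used up first by protodesilylation or by acyl transfer to the aryl ester.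
   - Fallback (known chemistry only): it sets out from alkynoate 6 and comes back at target 16.
   - Commercial methyl (E)-3-methoxybut-2-enoate is gamma-deprotonated with LiN(iPr)2 and silylated with TMSCl to give 1,3-dimethoxy-1-(trimethylsilyloxy)buta-1,3-diene F1. This is the ester-free diene class on which the known alkynoate benzannulations rest.
   - Heating F1 with 6 in toluene should give the cyclohexadiene cycloadduct F2, not isolated. On dilute HCl it loses methanol and the silyl group to give methyl 2-(benzyloxy)-4-[(2-hydroxy-4-methoxy-6-methylbenzoyl)oxy]-3,6-dimethylbenzoate F3.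
   - The missing C3 carboxyl is then put on the only free position ortho to the ring A phenol. MgCl2, Et3N and paraformaldehyde in MeCN (Casnati-Skattebøl ortho-formylation) should give the 3-formyl depside F4.
   - Pinnick oxidation (NaClO2, NaH2PO4, 2-methyl-2-butene, tBuOH/H2O) should give the 3-carboxy depside F5. Its ring B benzyl ether is removed under the conditions of step 9 to give 16.

2. Step 7.
   - Risk: the amide base may add to the beta-methoxy carbon and displace methoxide instead of removing the gamma-proton. The crude trimethylsilyl ketene acetal may also be hydrolysed during handling.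
   - Fallback: it sets out from acetylmalonate 9 and comes back at protected depside 15. The O-methyl group is left out of the diene and no lithium amide is used.
   - 9 is silylated twice with TMSOTf and Et3N in Et2O (soft enolization) to give benzyl 2-[(benzyloxy)(trimethylsilyloxy)methylidene]-3-(trimethylsilyloxy)but-3-enoate F6.
   - F6 is heated with 6 as in step 8 to give the cyclohexadiene cycloadduct F7, not isolated. Dilute HCl should then give methyl 2-(benzyloxy)-4-{[3-(benzyloxycarbonyl)-2,4-dihydroxy-6-methylbenzoyl]oxy}-3,6-dimethylbenzoate F8.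
   - Methylation with MeI and K2CO3 in acetone should take place at the 4-OH, which is less hindered and less tightly chelated than the 2-OH held between two ester carbonyls. This gives 15.

3. Step 6.
   - Risk: competing methylation on carbon, or slow reaction of the strongly chelated enol, would leave a mixture that is hard to separate.
   - Fallback: it sets out from dibenzyl malonate 7 and comes back at enol ether 10 with no new intermediate.
   - 7 is condensed with trimethyl orthoacetate in acetic anhydride with catalytic ZnCl2 at 120 to 130 °C, the orthoester route used for alkoxymethylene malonates. This forms the C=C bond and the enol ether in one operation, so acylation and O-alkylation are both avoided.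

**Further compounds**

F1 | step 8 | 1,3-dimethoxy-1-(trimethylsilyloxy)buta-1,3-diene | C=C(OC)C=C(OC)O[Si](C)(C)C
F2 | step 8 | cyclohexa-1,4-diene cycloadduct of F1 and 6 (C2 methyl trimethylsilyl ketal, C5 CH2, racemic, not isolated) | COC1=CC(OC)(O[Si](C)(C)C)C(C(=O)Oc2cc(C)c(C(=O)OC)c(OCc3ccccc3)c2C)=C(C)C1
F3 | step 8 | methyl 2-(benzyloxy)-4-[(2-hydroxy-4-methoxy-6-methylbenzoyl)oxy]-3,6-dimethylbenzoate | COC(=O)c1c(C)cc(OC(=O)c2c(C)cc(OC)cc2O)c(C)c1OCc1ccccc1
F4 | step 8 | methyl 2-(benzyloxy)-4-[(3-formyl-2-hydroxy-4-methoxy-6-methylbenzoyl)oxy]-3,6-dimethylbenzoate | COC(=O)c1c(C)cc(OC(=O)c2c(C)cc(OC)c(C=O)c2O)c(C)c1OCc1ccccc1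
F5 | step 8 | methyl 2-(benzyloxy)-4-[(3-carboxy-2-hydroxy-4-methoxy-6-methylbenzoyl)oxy]-3,6-dimethylbenzoate | COC(=O)c1c(C)cc(OC(=O)c2c(C)cc(OC)c(C(=O)O)c2O)c(C)c1OCc1ccccc1
F6 | step 7 | benzyl 2-[(benzyloxy)(trimethylsilyloxy)methylidene]-3-(trimethylsilyloxy)but-3-enoate | C=C(O[Si](C)(C)C)C(C(=O)OCc1ccccc1)=C(OCc1ccccc1)O[Si](C)(C)C
F7 | step 7 | cyclohexa-1,4-diene cycloadduct of F6 and 6 (C2 benzyl trimethylsilyl ketal, C4 silyl enol ether, C5 CH2, racemic, not isolated) | C[Si](C)(C)OC1=C(C(=O)OCc2ccccc2)C(OCc2ccccc2)(O[Si](C)(C)C)C(C(=O)Oc2cc(C)c(C(=O)OC)c(OCc3ccccc3)c2C)=C(C)C1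
F8 | step 7 | methyl 2-(benzyloxy)-4-{[3-(benzyloxycarbonyl)-2,4-dihydroxy-6-methylbenzoyl]oxy}-3,6-dimethylbenzoate | COC(=O)c1c(C)cc(OC(=O)c2c(C)cc(O)c(C(=O)OCc3ccccc3)c2O)c(C)c1OCc1ccccc1
F0 | step 6 | none | none
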